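## Analysis of the target

Testudinariol A (22) is a C2-symmetric C30 bis-ether. Two 2-isopropenylcyclopentanols are each bonded through C5 to C2' of an oxane, and the two oxanes are joined through exocyclic C5'=C7' double bonds and the two-carbon bridge C8'–C8''. Locants used throughout: cyclopentane C1 (carbinol), C2 (isopropenyl-bearing), C3, C4, C5; oxane O, C2' (on C5), C3', C4', C5' (alkylidene), C6'; tether C7' (vinylic CH) and C8'; double primes for the second half. Each half holds four stereocentres, (1S,2R,5S,2'R): on the cyclopentane the hydroxyl is cis to the isopropenyl group and trans to the oxanyl group, and along the chain C1–C5–C2'–C3' the C4 substituent on C5 and the oxygen on C2' are anti. Both trisubstituted alkenes are (Z), with C8' cis to C6' and trans to C4', although these two ring carbons differ only by the neighbouring oxygen. Sensitive groups are the allylic ether C6'–O, the 1,1-disubstituted alkenes and the homoallylic alcohols (all acid-labile), and, in late intermediates, a C1 aldehyde whose α-carbon C5 can epimerise and whose β-oxygen can be eliminated. The difficulty lies in the symmetry: the halves are too far apart to influence each other, so every stereochemical event must be reagent-controlled and must succeed twice, and the alkene geometry has to be set where the ring offers almost no steric bias. The strategy rests on the open-chain form of each half: C1 is then a hydroxymethyl group on C5 and C2' carries oxygen, so C1–C5–C2' is the retron of a 2,3-epoxy alcohol, and the arm C4–C3–C2 with its CMe2 terminus is a homoprenyl nucleophile that can be attached to C5 with inversion and later serves as the ene partner of C1.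

## Retrosynthetic reasoning

Cyclopentanes, C1–C2. Each cyclopentanol of 22 has a hydroxyl on C1 next to an isopropenyl group on C2, the pattern left by an intramolecular carbonyl-ene reaction. Cutting C1–C2 in both halves gives dialdehyde 21, in which C2 is the inner carbon of a 2-methylpropenyl terminus. The cut removes two stereocentres per half and leaves C5 as the only control element. The forward reaction must place the hydroxyl cis to the isopropenyl group and trans to the oxanyl group.

Oxanes, O–C6'. 21 is the oxidation product of diol 20. Each oxane of 20 is opened at O–C6' and not at O–C2': C6' is a primary allylic carbon, well suited to SN2 displacement, and the stereogenic C2'–O bond stays intact, so its configuration is carried through. This gives bis(allylic chloride) 19, then hexaol 18 by exchange of chloride for hydroxyl, and 18 is tetraol 17 without its two silyl groups. The forward closure has to choose C6' over C7' and the C2' oxygen over the C1 oxygen; ring size decides the latter.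

Key disconnection, C4–C5. 17 contains twice the unit C1H2OH–C5H(alkyl)–C2'H(OH) with the anti relationship. Cutting C4–C5 reveals a trans-2,3-epoxy alcohol and a homoprenyl nucleophile: bis(epoxy alcohol) 12 and cuprate 16, which comes from organolithium 15, iodide 14 and bromide 13. This cut is preferred over C5–C2' because the anti relationship then follows from SN2 inversion instead of from a diastereoselective carbonyl addition, and because both stereocentres of a half come from one catalytic step. The forward reaction has to open both epoxides at C5 and not at C2'.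

Epoxides. The epoxides of 12 go back to the (E)-allylic alcohols of tetraene diol 11 by catalytic asymmetric epoxidation (Sharpless). 11 is achiral, so all absolute configuration enters here under catalyst control, identically in both halves. The two inner alkenes carry no free hydroxyl and must stay untouched.

C5=C2' alkenes. 11 derives from diester 8 by a two-carbon extension at each end: reduction to dialdehyde 9, (E)-selective olefination to bis(enoate) 10, and reduction.

C3'–C4' bonds. 8 is a twofold γ,δ-unsaturated ester, the retron of a Claisen rearrangement. Cutting both C3'–C4' bonds leads through bis(ketene acetal) 7 to bis(allylic alcohol) 6. This is where the alkene geometry is decided: in the chair transition state the tether sits equatorial, which places C8' trans to C4', as 22 requires.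

C5'–C7' bonds. 6 is cut at both C5'–C7' bonds into one molecule of succinaldehyde 2, which supplies C7', C8', C8'' and C7'', and two molecules of alkenyllithium 5. 5 comes from bromide 4 and alcohol 3, and 2 comes from acetal 1. The carbinol configuration of 6 is irrelevant because the Claisen step erases it.

## Alternatives that were turned down

Alternative 1: Both O–C2' bonds are cut by a retro-oxa-Michael reaction, leading to the achiral tetraene diol dialdehyde A2. In the forward key step a chiral primary ammonium salt would condense with both α-branched enals of A2. Each C6' hydroxyl would add to C2' of the iminium ion (6-exo-trig) and the enamine would be protonated at C5, giving dialdehyde A1. A1 is identical with 21 and lies one step from 22. In its favour: it is by far the shortest approach, needs no protecting groups, and sets C2' and C5 of both halves catalytically. Against it: α-branched enals are sluggish iminium substrates. C5 would be set by protonation of an enamine, a step that is hard to control and must deliver the anti relationship to C2'. Oxa-Michael addition is reversible, so C2' and C5 of A1 can equilibrate under the conditions that form them. An allylic primary alcohol is a weak nucleophile. On step economy this alternative is clearly stronger. The chosen route offers instead stereospecific events (syn oxygen transfer, SN2 inversion) that fix the relative configuration by mechanism, and a catalytic epoxidation of well-understood scope for the absolute configuration.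

Alternative 2: The bonds C7'–C8' and C7''–C8'' are cut, giving two copies of the (Z)-alkenyl iodide A4 and the succinate bis(N-acyloxyphthalimide) A5 as a two-carbon linker. The forward key step is an electroreductive decarboxylative coupling catalysed by NiCl2(dme) and 2,2'-bipyridine, carried out twice on A5, giving the bis(silyl ether) A3, which is then desilylated. In its favour: it is the most convergent plan. The fully elaborated half is made once and purified before the union, the coupling happens far from any stereocentre, and the squared-selectivity problem of a two-directional synthesis disappears. Against it: the difficulty moves into A4. An exocyclic iodomethylidene of defined (Z) geometry is needed on a ring carbon whose two neighbours differ only by oxygen versus carbon, and no olefination distinguishes them reliably. The four stereocentres of A4 still need a full asymmetric synthesis. The double coupling must succeed twice on one small linker while reduction of the radical, homocoupling of A4 and isomerisation of the (Z)-alkenyl–nickel species compete. In convergence this alternative is stronger. The chosen route answers with a geometry-defining Claisen step of high reliability at the outset and with a tether that is present from the first C–C bond formation.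

Alternative 3: Both C2'–C3' bonds are cut, giving the C12 bis-Grignard reagent A7 and two equivalents of the α-branched β-alkoxy aldehyde A8. In the forward key step A8 would be held as a six-membered magnesium chelate between the formyl and the ether oxygen. A7 would add to the face away from the homoprenyl group, giving diol A6 with the anti C5/C2' relationship. In its favour: regiochemistry is not an issue. C5 is made once in a small fragment that can be purified, and C1 is differentiated from the start, so in protecting-group logic it is at least as good as the chosen route. Against it: six-membered chelates steer alkyl Grignard additions only moderately, and chelate and Felkin modes give opposite C2' epimers. These epimers differ at one remote carbinol, are hard to separate, and the error counts twice. A8 can racemise by enolisation under the basic conditions. A7 needs the same (Z,Z)-configured diene core as diester 8 of the chosen route, one carbon shorter on each side, and then reduction and halogenation, so no steps are saved. The comparison is a mirror image: here regiocontrol is certain and diastereocontrol is the weak point. In the chosen route diastereocontrol is built in by inversion, and the regiochemical error gives a 1,2-diol that can be destroyed chemically.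

Key step: step 10

Remark: 1 is used as the commercial cis/trans mixture and 6 is carried on as a mixture of its racemic and meso forms; neither matters, because these centres are lost in steps 1 and 4.

## Route

Step 1
Reactants: 1 2,5-dimethoxytetrahydrofuran
Product: 2 succinaldehyde (butanedial)
Conditions: H2O, 90 °C, MeOH/H2O distilled off; extraction, distillation; used at once
Reagents that add atoms: water, O
Why: Hydrolysis of the cyclic bis(methyl acetal); removal of methanol drives the equilibrium to the dialdehyde, which is used fresh because it oligomerises on standing.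

Step 2
Reactants: 3 2-bromoprop-2-en-1-ol
Product: 4 [(2-bromoprop-2-en-1-yl)oxy](tert-butyl)dimethylsilane
Conditions: TBSCl, imidazole, CH2Cl2, 0 °C → rt
Reagents that add atoms: tert-butyldimethylsilyl chloride, CC(C)(C)[Si](C)(C)Cl
Why: Standard silylation of a primary allylic alcohol; the vinyl bromide is not affected.

Step 3
Reactants: 2 succinaldehyde; 4 [(2-bromoprop-2-en-1-yl)oxy](tert-butyl)dimethylsilane
Product: 6 2,7-bis[(tert-butyldimethylsilyloxy)methyl]octa-1,7-diene-3,6-diol, via alkenyllithium 5 (not isolated)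
Conditions: 4 (3 equiv), t-BuLi (6 equiv), Et2O, −78 °C; then 2 (1 equiv), −78 → −40 °C; aq NH4Cl
Reagents that add atoms: none
Why: Two molecules of 4 are consumed for each molecule of 2: bromine–lithium exchange on the vinyl bromide gives 5, and one molecule of 5 adds 1,2 to each of the two formyl groups of 2 (twofold carbonyl addition). 6 therefore holds the two C3 units from 4 and the C4 unit from 2, and the excess of 5 covers what is lost to side reactions. The two carbinol centres form without control, which is harmless because step 4 converts them into sp2 carbons.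

Step 4
Reactants: 6 2,7-bis[(tert-butyldimethylsilyloxy)methyl]octa-1,7-diene-3,6-diol
Product: 8 diethyl (4Z,8Z)-4,9-bis[(tert-butyldimethylsilyloxy)methyl]dodeca-4,8-dienedioate, via bis(ketene acetal) 7 (not isolated)
Conditions: MeC(OEt)3 (excess), EtCO2H (cat.), 140 °C, EtOH distilled off
Reagents that add atoms: triethyl orthoacetate, CC(OCC)(OCC)OCC
Why: Twofold Johnson–Claisen rearrangement: each allylic alcohol exchanges into the orthoester, loses ethanol to give 7 and rearranges through a chair transition state with the tether equatorial. C8' therefore ends up trans to the new C4' chain and cis to the silyloxymethyl group, which is (Z) by the sequence rules; the carbinol centres disappear.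

Step 5
Reactants: 8 diethyl (4Z,8Z)-4,9-bis[(tert-butyldimethylsilyloxy)methyl]dodeca-4,8-dienedioate
Product: 9 (4Z,8Z)-4,9-bis[(tert-butyldimethylsilyloxy)methyl]dodeca-4,8-dienedial
Conditions: i-Bu2AlH (2.1 equiv), toluene, −78 °C; MeOH, then aq potassium sodium tartrate
Reagents that add atoms: none
Why: Partial reduction of the ethyl esters; at −78 °C the tetrahedral aluminium hemiacetal persists and releases the aldehyde only on work-up.

Step 6
Reactants: 9 (4Z,8Z)-4,9-bis[(tert-butyldimethylsilyloxy)methyl]dodeca-4,8-dienedial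
Product: 10 diethyl (2E,6Z,10Z,14E)-6,11-bis[(tert-butyldimethylsilyloxy)methyl]hexadeca-2,6,10,14-tetraenedioate
Conditions: (EtO)2P(O)CH2CO2Et, NaH, THF, 0 °C → rt
Reagents that add atoms: triethyl phosphonoacetate, CCOC(=O)CP(=O)(OCC)OCC
Why: Horner–Wadsworth–Emmons olefination with a stabilised phosphonate, which gives the (E)-enoates; silyl ethers and trisubstituted alkenes are inert.

Step 7
Reactants: 10 diethyl (2E,6Z,10Z,14E)-6,11-bis[(tert-butyldimethylsilyloxy)methyl]hexadeca-2,6,10,14-tetraenedioate
Product: 11 (2E,6Z,10Z,14E)-6,11-bis[(tert-butyldimethylsilyloxy)methyl]hexadeca-2,6,10,14-tetraene-1,16-diol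
Conditions: i-Bu2AlH (5 equiv), CH2Cl2, −78 → 0 °C; aq potassium sodium tartrate
Reagents that add atoms: none
Why: 1,2-Reduction of the enoates to the (E)-allylic alcohols; the hydride does not add to the alkenes.

Step 8
Reactants: 11 (2E,6Z,10Z,14E)-6,11-bis[(tert-butyldimethylsilyloxy)methyl]hexadeca-2,6,10,14-tetraene-1,16-diol
Product: 12 (2R,3R,6Z,10Z,14R,15R)-6,11-bis[(tert-butyldimethylsilyloxy)methyl]-2,3:14,15-diepoxyhexadeca-6,10-diene-1,16-diol
Conditions: Ti(OiPr)4 (0.2 equiv), D-(−)-diethyl tartrate (0.24 equiv), t-BuOOH (4 equiv, anhydrous), 4 Å molecular sieves, CH2Cl2, −20 °C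
Reagents that add atoms: tert-butyl hydroperoxide, CC(C)(C)OO
Why: Sharpless asymmetric epoxidation: only the two primary allylic alcohols can bind to the catalyst formed from Ti(OiPr)4 and the tartrate, so the inner alkenes (allylic silyl ethers) are left alone. With the D-(−)-tartrate each (E)-allylic alcohol gives the (2R,3R)-epoxy alcohol, which sets C5 and C2' of both halves. Because the reaction runs twice on one molecule, a wrong-face event gives a separable diastereomer and not the enantiomer.

Step 9
Reactants: 13 5-bromo-2-methylpent-2-ene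
Product: 14 5-iodo-2-methylpent-2-ene
Conditions: NaI, acetone, reflux
Reagents that add atoms: sodium iodide, [Na+].[I-]
Why: Finkelstein exchange (SN2), driven by precipitation of NaBr; the iodide is needed for a clean iodine–lithium exchange in step 10.

Step 10
Reactants: 12 (2R,3R,6Z,10Z,14R,15R)-6,11-bis[(tert-butyldimethylsilyloxy)methyl]-2,3:14,15-diepoxyhexadeca-6,10-diene-1,16-diol; 14 5-iodo-2-methylpent-2-ene
Product: 17 (2S,3R,6Z,10Z,14R,15S)-6,11-bis[(tert-butyldimethylsilyloxy)methyl]-2,15-bis(4-methylpent-3-en-1-yl)hexadeca-6,10-diene-1,3,14,16-tetraol, via 4-methylpent-3-enyllithium 15 (not isolated), via lithium bis(4-methylpent-3-enyl)cuprate 16 (not isolated)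
Conditions: 14 (16 equiv), t-BuLi (32 equiv), pentane–Et2O, −78 °C → rt; CuI (8 equiv), Et2O, −40 °C; then 12, −40 → −10 °C; aq NH4Cl
Reagents that add atoms: none
Why: t-BuLi converts 14 into 15 by iodine–lithium exchange, and two equivalents of 15 with CuI give the lithium dialkylcuprate 16, a reagent of monovalent copper. 16 first deprotonates the C1 hydroxyls; the cuprate held near each lithium alkoxide then attacks the neighbouring epoxide carbon C5 from the side opposite the C5–O bond (SN2-type oxidative addition at copper, then reductive elimination), forming C4–C5. The closest known reaction type is the opening of trans-2,3-epoxy alcohols at C-2 by lithium dialkylcuprates, which gives anti-2-alkyl-1,3-diols. No ring is closed. C5 is set by inversion at the (R)-configured epoxide carbon and becomes (S), so that the homoprenyl group and the C2' hydroxyl are anti; C2' keeps the (R) configuration installed under control of the tartrate ligand in step 8, because its C–O bond is not broken. The step needs regioselectivity for C5 over C2' at both epoxides; this rests on the free C1 alkoxide next to C5 and on the soft cuprate, not on sterics, because C3' is an unbranched methylene that does not shield C2', so some opening at C2' must be expected. The resulting regioisomers contain a C1/C5 1,2-diol and can be cleaved with NaIO4 before chromatography, which should leave 17 as the only polyol. The allylic silyl ethers and the isolated alkenes are inert to 16, and the excess of 16 covers the ligand lost in the deprotonation.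

Step 11
Reactants: 17 (2S,3R,6Z,10Z,14R,15S)-6,11-bis[(tert-butyldimethylsilyloxy)methyl]-2,15-bis(4-methylpent-3-en-1-yl)hexadeca-6,10-diene-1,3,14,16-tetraol
Product: 18 (2S,3R,6Z,10Z,14R,15S)-6,11-bis(hydroxymethyl)-2,15-bis(4-methylpent-3-en-1-yl)hexadeca-6,10-diene-1,3,14,16-tetraol
Conditions: Bu4NF, THF, 0 °C → rt
Reagents that add atoms: none
Why: Fluoride-induced cleavage of the two primary allylic silyl ethers; nothing else in the molecule reacts with fluoride.

Step 12
Reactants: 18 (2S,3R,6Z,10Z,14R,15S)-6,11-bis(hydroxymethyl)-2,15-bis(4-methylpent-3-en-1-yl)hexadeca-6,10-diene-1,3,14,16-tetraol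
Product: 19 (2S,3R,6Z,10Z,14R,15S)-6,11-bis(chloromethyl)-2,15-bis(4-methylpent-3-en-1-yl)hexadeca-6,10-diene-1,3,14,16-tetraol
Conditions: NCS (3 equiv), Me2S (3.5 equiv), CH2Cl2, −20 → 0 °C
Reagents that add atoms: N-chlorosuccinimide, O=C1CCC(=O)N1Cl
Why: Corey–Kim chlorination: only the allylic alkoxysulfonium ions are displaced by chloride at this temperature, at the primary carbon and without allylic transposition. The saturated primary (C1) and secondary (C2') hydroxyls return unchanged on work-up, and the (Z) geometry is kept.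

Step 13
Reactants: 19 (2S,3R,6Z,10Z,14R,15S)-6,11-bis(chloromethyl)-2,15-bis(4-methylpent-3-en-1-yl)hexadeca-6,10-diene-1,3,14,16-tetraol
Product: 20 (2R,2'R,5Z,5'Z)-5,5'-(butane-1,4-diylidene)bis{2-[(2S)-1-hydroxy-6-methylhept-5-en-2-yl]oxane}
Conditions: NaH (6 equiv), Bu4NI (cat.), THF (high dilution), 0 °C → rt
Reagents that add atoms: none
Why: Williamson etherification: each C2' alkoxide displaces the primary allylic chloride at C6' (6-exo-tet), whereas the C1 alkoxide could only close an eight-membered ring. C2' keeps its configuration because its C–O bond is not broken, and direct SN2 at C6' leaves the (Z)-alkene in place.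

Step 14
Reactants: 20 (2R,2'R,5Z,5'Z)-5,5'-(butane-1,4-diylidene)bis{2-[(2S)-1-hydroxy-6-methylhept-5-en-2-yl]oxane}
Product: 21 (2R,2'R,5Z,5'Z)-5,5'-(butane-1,4-diylidene)bis{2-[(2R)-6-methyl-1-oxohept-5-en-2-yl]oxane}
Conditions: Dess–Martin periodinane (2.6 equiv), CH2Cl2, 0 °C → rt; used at once
Reagents that add atoms: none
Why: Dess–Martin oxidation of both primary alcohols under nearly neutral, base-free conditions, chosen to avoid epimerisation at C5 and β-elimination of the ring oxygen. The change of descriptor at C5 is only a change of priorities.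

Step 15
Reactants: 21 (2R,2'R,5Z,5'Z)-5,5'-(butane-1,4-diylidene)bis{2-[(2R)-6-methyl-1-oxohept-5-en-2-yl]oxane}
Product: 22 testudinariol A, (1S,1'S,2R,2'R,5S,5'S)-5,5'-[butane-1,4-diylidenebis((2R,5Z)-oxane-5,2-diyl)]bis[2-(prop-1-en-2-yl)cyclopentan-1-ol]
Conditions: Me2AlCl (2.2 equiv), CH2Cl2, −78 °C; cold 1 M HCl
Reagents that add atoms: none
Why: Twofold Lewis-acid-promoted intramolecular carbonyl-ene reaction: Me2AlCl activates each formyl group, the C2=CMe2 alkene adds through C2 to C1, and a methyl hydrogen passes to oxygen, leaving the isopropenyl group. The six-membered ene array is cis-fused to the forming cyclopentane, which places hydroxyl and isopropenyl cis, and the oxanyl group on C5 takes the face away from the aluminium-bound oxygen, which places it trans to the hydroxyl; C5 thus controls C1 and C2. The aluminium alkoxide loses methane, which removes the proton that could otherwise isomerise the product.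

## Compound list

1 | 2,5-dimethoxytetrahydrofuran (cis/trans mixture) | COC1CCC(OC)O1 | starting material
2 | succinaldehyde (butanedial) | O=CCCC=O | intermediate
3 | 2-bromoprop-2-en-1-ol | OCC(Br)=C | starting material
4 | [(2-bromoprop-2-en-1-yl)oxy](tert-butyl)dimethylsilane | C=C(Br)CO[Si](C)(C)C(C)(C)C | intermediate
5 | [3-(tert-butyldimethylsilyloxy)prop-1-en-2-yl]lithium | [Li]C(=C)CO[Si](C)(C)C(C)(C)C | intermediate (not isolated)
6 | 2,7-bis[(tert-butyldimethylsilyloxy)methyl]octa-1,7-diene-3,6-diol (racemic plus meso) | C=C(CO[Si](C)(C)C(C)(C)C)C(O)CCC(O)C(=C)CO[Si](C)(C)C(C)(C)C | intermediate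
7 | 3,6-bis[(1-ethoxyethenyl)oxy]-2,7-bis[(tert-butyldimethylsilyloxy)methyl]octa-1,7-diene | C=C(OCC)OC(CCC(OC(=C)OCC)C(=C)CO[Si](C)(C)C(C)(C)C)C(=C)CO[Si](C)(C)C(C)(C)C | intermediate (not isolated)
8 | diethyl (4Z,8Z)-4,9-bis[(tert-butyldimethylsilyloxy)methyl]dodeca-4,8-dienedioate | CCOC(=O)CC/C(CO[Si](C)(C)C(C)(C)C)=C/CC/C=C(CO[Si](C)(C)C(C)(C)C)/CCC(=O)OCC | intermediate
9 | (4Z,8Z)-4,9-bis[(tert-butyldimethylsilyloxy)methyl]dodeca-4,8-dienedial | O=CCC/C(CO[Si](C)(C)C(C)(C)C)=C/CC/C=C(CO[Si](C)(C)C(C)(C)C)/CCC=O | intermediate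
10 | diethyl (2E,6Z,10Z,14E)-6,11-bis[(tert-butyldimethylsilyloxy)methyl]hexadeca-2,6,10,14-tetraenedioate | CCOC(=O)/C=C/CC/C(CO[Si](C)(C)C(C)(C)C)=C/CC/C=C(CO[Si](C)(C)C(C)(C)C)/CC/C=C/C(=O)OCC | intermediate
11 | (2E,6Z,10Z,14E)-6,11-bis[(tert-butyldimethylsilyloxy)methyl]hexadeca-2,6,10,14-tetraene-1,16-diol | OC/C=C/CC/C(CO[Si](C)(C)C(C)(C)C)=C/CC/C=C(CO[Si](C)(C)C(C)(C)C)/CC/C=C/CO | intermediate
12 | (2R,3R,6Z,10Z,14R,15R)-6,11-bis[(tert-butyldimethylsilyloxy)methyl]-2,3:14,15-diepoxyhexadeca-6,10-diene-1,16-diol | OC[C@H]1O[C@@H]1CC/C(CO[Si](C)(C)C(C)(C)C)=C/CC/C=C(CO[Si](C)(C)C(C)(C)C)/CC[C@H]2O[C@@H]2CO | intermediate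
13 | 5-bromo-2-methylpent-2-ene | CC(C)=CCCBr | starting material
14 | 5-iodo-2-methylpent-2-ene | CC(C)=CCCI | intermediate
15 | 4-methylpent-3-enyllithium | [Li]CCC=C(C)C | intermediate (not isolated)
16 | lithium bis(4-methylpent-3-enyl)cuprate | [Li+].CC(C)=CCC[Cu-]CCC=C(C)C | intermediate (not isolated)
17 | (2S,3R,6Z,10Z,14R,15S)-6,11-bis[(tert-butyldimethylsilyloxy)methyl]-2,15-bis(4-methylpent-3-en-1-yl)hexadeca-6,10-diene-1,3,14,16-tetraol | CC(C)=CCC[C@H]([C@H](O)CC/C(CO[Si](C)(C)C(C)(C)C)=C/CC/C=C(CO[Si](C)(C)C(C)(C)C)/CC[C@@H](O)[C@H](CO)CCC=C(C)C)CO | intermediate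
18 | (2S,3R,6Z,10Z,14R,15S)-6,11-bis(hydroxymethyl)-2,15-bis(4-methylpent-3-en-1-yl)hexadeca-6,10-diene-1,3,14,16-tetraol | CC(C)=CCC[C@H]([C@H](O)CC/C(CO)=C/CC/C=C(CO)/CC[C@@H](O)[C@H](CO)CCC=C(C)C)CO | intermediate
19 | (2S,3R,6Z,10Z,14R,15S)-6,11-bis(chloromethyl)-2,15-bis(4-methylpent-3-en-1-yl)hexadeca-6,10-diene-1,3,14,16-tetraol | CC(C)=CCC[C@H]([C@H](O)CC/C(CCl)=C/CC/C=C(CCl)/CC[C@@H](O)[C@H](CO)CCC=C(C)C)CO | intermediate
20 | (2R,2'R,5Z,5'Z)-5,5'-(butane-1,4-diylidene)bis{2-[(2S)-1-hydroxy-6-methylhept-5-en-2-yl]oxane} | CC(C)=CCC[C@@H](CO)[C@H]1CC/C(=C/CC/C=C2/CC[C@H]([C@H](CO)CCC=C(C)C)OC2)CO1 | intermediate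
21 | (2R,2'R,5Z,5'Z)-5,5'-(butane-1,4-diylidene)bis{2-[(2R)-6-methyl-1-oxohept-5-en-2-yl]oxane} | CC(C)=CCC[C@@H](C=O)[C@H]1CC/C(=C/CC/C=C2/CC[C@H]([C@H](C=O)CCC=C(C)C)OC2)CO1 | intermediate
22 | testudinariol A, (1S,1'S,2R,2'R,5S,5'S)-5,5'-[butane-1,4-diylidenebis((2R,5Z)-oxane-5,2-diyl)]bis[2-(prop-1-en-2-yl)cyclopentan-1-ol] | C=C(C)[C@H]1CC[C@H]([C@H]2CC/C(=C/CC/C=C3/CC[C@H]([C@H]4CC[C@H](C(=C)C)[C@@H]4O)OC3)CO2)[C@H]1O | target

## Step count and least certain steps

Total: 15 steps. Longest linear sequence: 13 steps (steps 2–8 and 10–15 from 3; equally long from 1 through steps 1, 3–8 and 10–15).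

Step 10 (key step). The most likely failure is erosion of regioselectivity: opening at C2' instead of C5 at one or both epoxides. The unbranched C3' methylene gives no steric protection, and both openings must be correct, so the per-epoxide selectivity counts twice. Thermal decomposition of the cuprate before the second opening is a further risk. Fallback: make C5 the α-carbon of a carboxylate, for which C-2 opening by dialkylcuprates is strongly preferred. It sets out from 12, which is oxidised (TEMPO cat., PhI(OAc)2, aqueous MeCN) to the bis(glycidic acid) (2S,3R,6Z,10Z,14R,15S)-6,11-bis[(tert-butyldimethylsilyloxy)methyl]-2,3:14,15-diepoxyhexadeca-6,10-dienedioic acid F1. Cuprate 16 opens F1 at C5 with the same inversion and gives the bis(β-hydroxy acid) (2R,3R,6Z,10Z,14R,15R)-6,11-bis[(tert-butyldimethylsilyloxy)methyl]-3,14-dihydroxy-2,15-bis(4-methylpent-3-en-1-yl)hexadeca-6,10-dienedioic acid F2. Reduction of F2 with LiAlH4 in THF returns to the route at 17.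

Step 15. The most likely failure is poor control of the relative configuration at C1 and C2 in one or both rings. A bidentate aluminium complex between the formyl oxygen and the oxane oxygen would turn the carbonyl toward the ring oxygen and favour the 1,5-cis cyclopentanol. Enolisation at C5 or β-elimination of the ring oxygen would also erase the controlling centre. Fallback: carry out the ene cyclisation before the oxanes exist, on a substrate whose C2' oxygen is a non-chelating silyl ether. It sets out from 17, which is persilylated (Et3SiCl, imidazole) to the tetrakis(triethylsilyl) ether (2S,3R,6Z,10Z,14R,15S)-6,11-bis[(tert-butyldimethylsilyloxy)methyl]-2,15-bis(4-methylpent-3-en-1-yl)-1,3,14,16-tetrakis(triethylsilyloxy)hexadeca-6,10-diene F3. Swern oxidation converts the primary triethylsilyl ethers directly into aldehydes and leaves the secondary triethylsilyl and the tert-butyldimethylsilyl ethers, giving the dialdehyde (2R,3R,6Z,10Z,14R,15R)-6,11-bis[(tert-butyldimethylsilyloxy)methyl]-2,15-bis(4-methylpent-3-en-1-yl)-3,14-bis(triethylsilyloxy)hexadeca-6,10-dienedial F4. Me2AlCl then closes both rings to the bis(cyclopentanol) (1S,1'S,2R,2'R,5S,5'S)-5,5'-{(1R,4Z,8Z,12R)-4,9-bis[(tert-butyldimethylsilyloxy)methyl]-1,12-bis(triethylsilyloxy)dodeca-4,8-diene-1,12-diyl}bis[2-(prop-1-en-2-yl)cyclopentan-1-ol] F5. Bu4NF gives the hexaol (1S,1'S,2R,2'R,5R,5'R)-5,5'-[(1R,4Z,8Z,12R)-1,12-dihydroxy-4,9-bis(hydroxymethyl)dodeca-4,8-diene-1,12-diyl]bis[2-(prop-1-en-2-yl)cyclopentan-1-ol] F6. NCS/Me2S gives the bis(allylic chloride) (1S,1'S,2R,2'R,5R,5'R)-5,5'-[(1R,4Z,8Z,12R)-4,9-bis(chloromethyl)-1,12-dihydroxydodeca-4,8-diene-1,12-diyl]bis[2-(prop-1-en-2-yl)cyclopentan-1-ol] F7. NaH closes both oxanes, since only the C2' alkoxide reaches C6' through a six-membered transition state, and the sequence comes back to the route at 22.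

Step 3. The most likely failure is loss of the organolithium before the second addition: the first adduct can close onto the remaining formyl group as a lithium lactolate that reacts slowly at −78 °C, and on warming 5 can decompose by β-elimination of silanolate or by silyl migration. Oligomerisation of 2 is a further risk. Fallback: use a reagent without a leaving group. It sets out from 3, which with t-BuLi (3 equiv, Et2O, −78 → 0 °C) gives the O,2-dilithio derivative lithium 2-lithioprop-2-en-1-olate F8, stable at 0 °C. Two molecules of F8 add to one molecule of 2 to give the tetraol 2,7-dimethylideneoctane-1,3,6,8-tetraol F9. Selective silylation of the two primary allylic hydroxyls of F9 (TBSCl, 2 equiv, imidazole, −20 °C) returns to the route at 6.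

Step 12 (with step 13). The most likely failure is loss of chemoselectivity in the chlorination: partial substitution or methylthiomethyl ether formation at the free C1 hydroxyl, or incomplete conversion because the other hydroxyls tie up the reagent. Fallback: differentiate C1 by protection. It sets out from 17, which is silylated at the primary hydroxyls (TBDPSCl, imidazole, 0 °C) to (2S,3R,6Z,10Z,14R,15S)-6,11-bis[(tert-butyldimethylsilyloxy)methyl]-1,16-bis(tert-butyldiphenylsilyloxy)-2,15-bis(4-methylpent-3-en-1-yl)hexadeca-6,10-diene-3,14-diol F10. PPTS in MeOH removes only the primary tert-butyldimethylsilyl groups and gives (2S,3R,6Z,10Z,14R,15S)-1,16-bis(tert-butyldiphenylsilyloxy)-6,11-bis(hydroxymethyl)-2,15-bis(4-methylpent-3-en-1-yl)hexadeca-6,10-diene-3,14-diol F11. NCS/Me2S gives (2S,3R,6Z,10Z,14R,15S)-1,16-bis(tert-butyldiphenylsilyloxy)-6,11-bis(chloromethyl)-2,15-bis(4-methylpent-3-en-1-yl)hexadeca-6,10-diene-3,14-diol F12. NaH gives (2R,2'R,5Z,5'Z)-5,5'-(butane-1,4-diylidene)bis{2-[(2S)-1-(tert-butyldiphenylsilyloxy)-6-methylhept-5-en-2-yl]oxane} F13. Bu4NF removes the silyl groups and returns to the route at 20.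

## Further compounds

F1 | step 10 | (2S,3R,6Z,10Z,14R,15S)-6,11-bis[(tert-butyldimethylsilyloxy)methyl]-2,3:14,15-diepoxyhexadeca-6,10-dienedioic acid | OC(=O)[C@H]1O[C@@H]1CC/C(CO[Si](C)(C)C(C)(C)C)=C/CC/C=C(CO[Si](C)(C)C(C)(C)C)/CC[C@H]2O[C@@H]2C(O)=O
F2 | step 10 | (2R,3R,6Z,10Z,14R,15R)-6,11-bis[(tert-butyldimethylsilyloxy)methyl]-3,14-dihydroxy-2,15-bis(4-methylpent-3-en-1-yl)hexadeca-6,10-dienedioic acid | CC(C)=CCC[C@H]([C@H](O)CC/C(CO[Si](C)(C)C(C)(C)C)=C/CC/C=C(CO[Si](C)(C)C(C)(C)C)/CC[C@@H](O)[C@H](C(O)=O)CCC=C(C)C)C(O)=O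
F3 | step 15 | (2S,3R,6Z,10Z,14R,15S)-6,11-bis[(tert-butyldimethylsilyloxy)methyl]-2,15-bis(4-methylpent-3-en-1-yl)-1,3,14,16-tetrakis(triethylsilyloxy)hexadeca-6,10-diene | CC(C)=CCC[C@H]([C@H](O[Si](CC)(CC)CC)CC/C(CO[Si](C)(C)C(C)(C)C)=C/CC/C=C(CO[Si](C)(C)C(C)(C)C)/CC[C@@H](O[Si](CC)(CC)CC)[C@H](CO[Si](CC)(CC)CC)CCC=C(C)C)CO[Si](CC)(CC)CC
F4 | step 15 | (2R,3R,6Z,10Z,14R,15R)-6,11-bis[(tert-butyldimethylsilyloxy)methyl]-2,15-bis(4-methylpent-3-en-1-yl)-3,14-bis(triethylsilyloxy)hexadeca-6,10-dienedial | CC(C)=CCC[C@H]([C@H](O[Si](CC)(CC)CC)CC/C(CO[Si](C)(C)C(C)(C)C)=C/CC/C=C(CO[Si](C)(C)C(C)(C)C)/CC[C@@H](O[Si](CC)(CC)CC)[C@H](C=O)CCC=C(C)C)C=O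
F5 | step 15 | (1S,1'S,2R,2'R,5S,5'S)-5,5'-{(1R,4Z,8Z,12R)-4,9-bis[(tert-butyldimethylsilyloxy)methyl]-1,12-bis(triethylsilyloxy)dodeca-4,8-diene-1,12-diyl}bis[2-(prop-1-en-2-yl)cyclopentan-1-ol] | C=C(C)[C@H]1CC[C@H]([C@H](O[Si](CC)(CC)CC)CC/C(CO[Si](C)(C)C(C)(C)C)=C/CC/C=C(CO[Si](C)(C)C(C)(C)C)/CC[C@@H](O[Si](CC)(CC)CC)[C@H]2CC[C@H](C(=C)C)[C@@H]2O)[C@H]1O
F6 | step 15 | (1S,1'S,2R,2'R,5R,5'R)-5,5'-[(1R,4Z,8Z,12R)-1,12-dihydroxy-4,9-bis(hydroxymethyl)dodeca-4,8-diene-1,12-diyl]bis[2-(prop-1-en-2-yl)cyclopentan-1-ol] | C=C(C)[C@H]1CC[C@H]([C@H](O)CC/C(CO)=C/CC/C=C(CO)/CC[C@@H](O)[C@H]2CC[C@H](C(=C)C)[C@@H]2O)[C@H]1O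
F7 | step 15 | (1S,1'S,2R,2'R,5R,5'R)-5,5'-[(1R,4Z,8Z,12R)-4,9-bis(chloromethyl)-1,12-dihydroxydodeca-4,8-diene-1,12-diyl]bis[2-(prop-1-en-2-yl)cyclopentan-1-ol] | C=C(C)[C@H]1CC[C@H]([C@H](O)CC/C(CCl)=C/CC/C=C(CCl)/CC[C@@H](O)[C@H]2CC[C@H](C(=C)C)[C@@H]2O)[C@H]1O
F8 | step 3 | lithium 2-lithioprop-2-en-1-olate | [Li]OCC([Li])=C
F9 | step 3 | 2,7-dimethylideneoctane-1,3,6,8-tetraol (racemic plus meso) | OCC(=C)C(O)CCC(O)C(=C)CO
F10 | step 12 | (2S,3R,6Z,10Z,14R,15S)-6,11-bis[(tert-butyldimethylsilyloxy)methyl]-1,16-bis(tert-butyldiphenylsilyloxy)-2,15-bis(4-methylpent-3-en-1-yl)hexadeca-6,10-diene-3,14-diol | CC(C)=CCC[C@H]([C@H](O)CC/C(CO[Si](C)(C)C(C)(C)C)=C/CC/C=C(CO[Si](C)(C)C(C)(C)C)/CC[C@@H](O)[C@H](CO[Si](c1ccccc1)(c1ccccc1)C(C)(C)C)CCC=C(C)C)CO[Si](c1ccccc1)(c1ccccc1)C(C)(C)C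
F11 | step 12 | (2S,3R,6Z,10Z,14R,15S)-1,16-bis(tert-butyldiphenylsilyloxy)-6,11-bis(hydroxymethyl)-2,15-bis(4-methylpent-3-en-1-yl)hexadeca-6,10-diene-3,14-diol | CC(C)=CCC[C@H]([C@H](O)CC/C(CO)=C/CC/C=C(CO)/CC[C@@H](O)[C@H](CO[Si](c1ccccc1)(c1ccccc1)C(C)(C)C)CCC=C(C)C)CO[Si](c1ccccc1)(c1ccccc1)C(C)(C)C
F12 | step 12 | (2S,3R,6Z,10Z,14R,15S)-1,16-bis(tert-butyldiphenylsilyloxy)-6,11-bis(chloromethyl)-2,15-bis(4-methylpent-3-en-1-yl)hexadeca-6,10-diene-3,14-diol | CC(C)=CCC[C@H]([C@H](O)CC/C(CCl)=C/CC/C=C(CCl)/CC[C@@H](O)[C@H](CO[Si](c1ccccc1)(c1ccccc1)C(C)(C)C)CCC=C(C)C)CO[Si](c1ccccc1)(c1ccccc1)C(C)(C)C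
F13 | step 12 | (2R,2'R,5Z,5'Z)-5,5'-(butane-1,4-diylidene)bis{2-[(2S)-1-(tert-butyldiphenylsilyloxy)-6-methylhept-5-en-2-yl]oxane} | CC(C)=CCC[C@@H](CO[Si](c1ccccc1)(c1ccccc1)C(C)(C)C)[C@H]2CC/C(=C/CC/C=C3/CC[C@H]([C@H](CO[Si](c1ccccc1)(c1ccccc1)C(C)(C)C)CCC=C(C)C)OC3)CO2
A1 | alternative 1 | (2R,2'R,5Z,5'Z)-5,5'-(butane-1,4-diylidene)bis{2-[(2R)-6-methyl-1-oxohept-5-en-2-yl]oxane} (identical with 21) | CC(C)=CCC[C@H]([C@H]2CC/C(=C/CC/C=C3/CC[C@H]([C@H](C=O)CCC=C(C)C)OC3)CO2)C=O
A2 | alternative 1 | (2E,6Z,10Z,14E)-6,11-bis(hydroxymethyl)-2,15-bis(4-methylpent-3-en-1-yl)hexadeca-2,6,10,14-tetraenedial | O=C/C(CCC=C(C)C)=C/CC/C(CO)=C/CC/C=C(CO)/CC/C=C(/C=O)CCC=C(C)C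
A3 | alternative 2 | testudinariol A bis(tert-butyldimethylsilyl) ether | C=C(C)[C@H]1CC[C@H]([C@H]2CC/C(=C/CC/C=C3/CC[C@H]([C@H]4CC[C@H](C(=C)C)[C@@H]4O[Si](C)(C)C(C)(C)C)OC3)CO2)[C@H]1O[Si](C)(C)C(C)(C)C
A4 | alternative 2 | tert-butyl({(1S,2R,5R)-5-[(2R,5Z)-5-(iodomethylidene)oxan-2-yl]-2-(prop-1-en-2-yl)cyclopentyl}oxy)dimethylsilane | C=C(C)[C@H]1CC[C@H]([C@H]2CC/C(=C/I)CO2)[C@H]1O[Si](C)(C)C(C)(C)C
A5 | alternative 2 | bis(1,3-dioxoisoindolin-2-yl) butanedioate | O=C(CCC(=O)ON1C(=O)c2ccccc2C1=O)ON1C(=O)c2ccccc2C1=O
A6 | alternative 3 | (2S,3R,6Z,10Z,14R,15S)-6,11-bis[(tert-butyldimethylsilyloxy)methyl]-1,16-bis[(4-methoxyphenyl)methoxy]-2,15-bis(4-methylpent-3-en-1-yl)hexadeca-6,10-diene-3,14-diol | CC(C)=CCC[C@H]([C@H](O)CC/C(CO[Si](C)(C)C(C)(C)C)=C/CC/C=C(CO[Si](C)(C)C(C)(C)C)/CC[C@@H](O)[C@H](COCc1ccc(OC)cc1)CCC=C(C)C)COCc1ccc(OC)cc1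
A7 | alternative 3 | {(3Z,7Z)-3,8-bis[(tert-butyldimethylsilyloxy)methyl]deca-3,7-diene-1,10-diyl}bis(magnesium bromide) | Br[Mg]CC/C(CO[Si](C)(C)C(C)(C)C)=C/CC/C=C(CO[Si](C)(C)C(C)(C)C)/CC[Mg]Br
A8 | alternative 3 | (2S)-2-{[(4-methoxyphenyl)methoxy]methyl}-6-methylhept-5-enal | CC(C)=CCC[C@H](C=O)COCc1ccc(OC)cc1
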